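Atom numbering throughout is that of benzofuran (O1, C2, C3, C3a, C4 to C7, C7a). Compound numbers are those of the steps and of the compound list.

## Analysis of the target

The target is a dihydrochalcone: a 3-(4-methoxyphenyl)propanoyl chain on a fully substituted phloroglucinol ring (ring A) that is fused to a 2,3-dihydrofuran. Ring A carries OH at C4, a 3-methylbut-2-enyl (prenyl) group at C5, OH at C6 and the acyl group at C7; C2 carries a 2-hydroxypropan-2-yl group. C2 is the only stereocentre and is (S). It has no neighbour that could relay chirality, so a reagent or catalyst must set it; once formed it is an ether carbon without an acidic hydrogen and is configurationally safe. The sensitive groups are the prenyl alkene between two phenols (acid closes it to a chroman; electrophiles and strong bases attack it), the tertiary carbinol (ionisation in acid) and the electron-rich arene with free phenols (oxidation). The difficulty is regiochemical. Ring A has six different substituents, the furan oxygen must be the one ortho to the acyl group, and C5 and C7 are each flanked by two oxygens and are hard to tell apart. The strategy rests on one feature: C2 is an ether CH bound to O1 and lies five atoms from the benzylic C3 (C3–C3a–C7a–O1–C2). A carbene centre at C3 of an achiral aryl ether can therefore reach an OCH2 hydrogen through a five-membered transition state; insertion forms C2–C3, closes the furan ring and lets a chiral catalyst choose between two enantiotopic hydrogens.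

## Retrosynthetic reasoning

**C5–prenyl bond.** The last bond cut in target 23 is the one between C5 and the prenyl CH2. It is traced to a [3,3] shift of the tertiary allyl ether 21, made from alkyne 20, which comes from phenol 18 and the propargylic chloride 19. With C7 acylated and C3a part of the furan ring, C5 is the only ortho position of O4 that can rearomatise, so the shift has a single outlet and gives the linear prenyl group. The alkene enters last and never meets an organolithium, a brominating agent or a carbene. The forward sequence has to alkylate O4 only; the hydrogen bond of the C6 hydroxyl to the ketone ensures this without protecting groups.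

**C7–acyl bond.** Ketone 17 (and, after desilylation, 18) is cut into aryllithium 15 and the Weinreb amide 14, which comes from acid 12. A Friedel–Crafts acylation of the free phloroglucinol ether would not distinguish C5 from C7. A directed lithiation of a 4,6-bis-acetal would have to choose between C5 (two acetal oxygens) and C7 (one acetal oxygen and O1), which is not a safe choice. C7 is therefore marked as bromide 11 and the carbanion is made by halogen–lithium exchange.

**C7–Br bond.** Bromide 11 goes back to the dihydrobenzofuran 10. The forward bromination has to pick C7 over C5. C7 is ortho to the ring oxygen, the position that 5,7-dioxygenated chromans offer to electrophiles, and C5 sits between two triisopropylsilyloxy groups.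

**C2–C3 bond (key disconnection).** Cutting C2–C3 of 10 opens the furan ring and removes the stereocentre, leaving the achiral diazo compound 9. No other cut removes ring and stereocentre together from an achiral precursor. The forward step must decompose the diazo group on a chiral dirhodium carboxylate catalyst and insert the carbene into one of the two enantiotopic OCH2 hydrogens. The oxygen ortho to the carbene on the other side must carry no C–H bond at the 1,5 distance, which is why it is a silyl ether, and the tertiary oxygen must carry no O–H.

**Diazo group.** Diazo compound 9 is derived from hydrazone 8 by dehydrogenation, and 8 from aldehyde 7 by condensation. The aldehyde carbon becomes C3.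

**Ether bond O1–CH2 and the protecting groups.** Aldehyde 7 is the trisilyl derivative of triol 5. The O–CH2 bond of 5 is cut to a phenoxide and oxirane 3, which brings in C2 and the complete hydroxyisopropyl unit. Attack at the CH2 of 3 needs hot base, and silyl ethers ortho and para to a formyl group are vinylogous silyl esters that would not survive it. The two other oxygens are therefore acetals during the alkylation (compound 4, from phenol 2) and are exchanged for silyl ethers afterwards. Phenol 2 comes from aldehyde 1, whose hydrogen-bonded hydroxyl is the one left free by two equivalents of alkylating agent; this fixes early which oxygen becomes O1. The tertiary oxygen is capped as a triethylsilyl ether, not a trimethylsilyl ether, because the cap must survive hydrazone formation, bromination and chromatography; it is only slightly larger.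

## Alternatives that were turned down

**Alternative 1:** The cut is made inside ring A at C7–C7a. The open-chain triketo ester A1 (methyl 9-(4-methoxyphenyl)-2-(3-methylbut-2-en-1-yl)-3,5,7-trioxononanoate) would be folded by a magnesium alkoxide so that the carbon between its 5- and 7-carbonyl groups attacks the ester. Enolisation would give the prenylated acylphloroglucinol A2 (1-[2,4,6-trihydroxy-3-(3-methylbut-2-en-1-yl)phenyl]-3-(4-methoxyphenyl)propan-1-one).
- For: ring A is made with the acyl chain and one prenyl group in place, without protecting groups, and the acyl group needs no halogenation or lithiation. On that point it is stronger than the chosen route.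
- Against: A1 is a polycarbonyl chain that needs polyanion chemistry and can also close by aldol condensation to a resorcylate. A2 then has to be turned into the hydroxyisopropyl dihydrofuran by enantioselective epoxidation and cyclisation. Two hydroxyls flank the prenyl group; the one wanted (at C7a, hydrogen-bonded to the ketone) is the less nucleophilic, so the ring fusion would tend to form the wrong way. An asymmetric epoxidation on a free polyphenol also needs a protecting-group detour, and a second prenylation at C5 is still required.
- Comparison: the chosen route fixes O1 in step 2 and sets C2 with a catalyst at the moment the ring closes.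

**Alternative 2:** Here C2–C3 and O1–C2 are cut together. The ammonium phenol A3 ([2-hydroxy-4,6-bis(methoxymethoxy)benzyl]trimethylammonium iodide, reachable from aldehyde 2) would lose its amine under base to give the ortho-quinone methide A4 (3,5-bis(methoxymethoxy)-6-methylidenecyclohexa-2,4-dien-1-one). An ester-stabilised ylide of a chiral sulfide adds through carbon to the exocyclic methylene (C3), and the phenoxide displaces the sulfide at C2. The product is ester A5 (methyl (S)-4,6-bis(methoxymethoxy)-2,3-dihydrobenzofuran-2-carboxylate), which a methyl Grignard reagent would convert into the tertiary carbinol.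
- For: the bond formation is polar and robust, with no carbene to dimerise, and the acetals can stay on from the start, so the precursor is shorter. On reliability of ring closure and protecting-group economy it is as strong as or stronger than the chosen route.
- Against: C3 is an unsubstituted CH2, so the conjugate addition creates no stereocentre. C2 is the ylide carbon, which in the betaine carries an acidic hydrogen between ester and sulfonium and is fixed only in the displacement step. Induction would have to come from a stoichiometric chiral sulfide acting on an epimerisable centre, and A5 is an α-aryloxy ester that can racemise in base. The ester also needs an extra step to become the carbinol.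
- Comparison: the chosen route uses a catalytic amount of chiral material, and C2 is born as a non-epimerisable ether carbon with its side chain already at the right oxidation level.

**Alternative 3:** The C6–O bond and the C7–acyl bond are cut at once. Fluoride would convert the silyl triflate A6 ((S)-4-(methoxymethoxy)-2-[2-(methoxymethoxy)propan-2-yl]-5-(3-methylbut-2-en-1-yl)-7-(trimethylsilyl)-2,3-dihydrobenzofuran-6-yl trifluoromethanesulfonate) into the aryne A7 (the 6,7-didehydro compound). The carboxylate of acid 12 adds through oxygen at C6, the carbon remote from O1, and the C7 anion takes the acyl group from oxygen. This gives the ortho-hydroxy ketone A8 ((S)-1-[6-hydroxy-4-(methoxymethoxy)-2-[2-(methoxymethoxy)propan-2-yl]-5-(3-methylbut-2-en-1-yl)-2,3-dihydrobenzofuran-7-yl]-3-(4-methoxyphenyl)propan-1-one).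
- For: the union is convergent, and the polarisation of the aryne by O1 places oxygen at C6 and acyl at C7 in one step. On this regiochemical point it is stronger than the bromination and exchange of the chosen route.
- Against: it does nothing for the stereocentre, which must be made beforehand. A6 is a pentasubstituted arene with dihydrofuran, prenyl, acetals and an ortho silyl/triflate pair, and its C6 oxygen is installed, triflated and then re-created. The aryne is generated beside an alkene with allylic hydrogens, where ene and cycloaddition side reactions are typical. Step economy is the poorest of the four.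
- Comparison: the chosen route makes ring and stereocentre early from an achiral precursor six steps from aldehyde 1.

Key step: step 7

Assumption: the enantiomer of Rh2(PTAD)4 is chosen to give the (S) configuration at C2; the sense of induction for a carbene carrying hydrogen cannot be read with certainty from diaryl and aryl/alkyl carbenes, and is to be established on the first run.

## Route

Step 1
Reactants: 1 2,4,6-trihydroxybenzaldehyde
Product: 2 2-hydroxy-4,6-bis(methoxymethoxy)benzaldehyde
Conditions: MOMCl (2.2 equiv), i-Pr2NEt (2.5 equiv), CH2Cl2, 0 °C → rt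
Reagents that add atoms: chloromethyl methyl ether (MOMCl), COCCl
Why: Selective O-alkylation (Williamson-type acetal formation): the hydroxyl hydrogen-bonded to the formyl group is the least reactive, so two equivalents of the chloride take the para and one ortho oxygen and leave the chelated phenol that becomes O1. Acetals are used because they withstand the hot base of step 2.

Step 2
Reactants: 2 2-hydroxy-4,6-bis(methoxymethoxy)benzaldehyde; 3 2,2-dimethyloxirane
Product: 4 2-(2-hydroxy-2-methylpropoxy)-4,6-bis(methoxymethoxy)benzaldehyde
Conditions: 3 (3 equiv), Cs2CO3 (0.3 equiv), DMF, 90 °C, sealed tube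
Reagents that add atoms: none
Why: Base-catalysed SN2 opening of the epoxide by the phenoxide at its unsubstituted CH2; the alkoxide formed regenerates phenoxide, so the carbonate is catalytic. This makes the O1–CH2 bond and brings in C2 with its two enantiotopic hydrogens and the whole hydroxyisopropyl unit.

Step 3
Reactants: 4 2-(2-hydroxy-2-methylpropoxy)-4,6-bis(methoxymethoxy)benzaldehyde
Product: 5 2,4-dihydroxy-6-(2-hydroxy-2-methylpropoxy)benzaldehyde
Conditions: HCl (cat.), MeOH, 40 °C
Reagents that add atoms: none
Why: Acid-catalysed transacetalisation to methanol removes both methoxymethyl groups; the aldehyde and the tertiary alcohol tolerate dilute acid at this temperature. The acetal on the ortho oxygen must go because its OCH2O hydrogens would lie at the 1,5 distance from the carbene.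

Step 4
Reactants: 5 2,4-dihydroxy-6-(2-hydroxy-2-methylpropoxy)benzaldehyde
Product: 7 2-[2-methyl-2-(triethylsilyloxy)propoxy]-4,6-bis(triisopropylsilyloxy)benzaldehyde, via 2-(2-hydroxy-2-methylpropoxy)-4,6-bis(triisopropylsilyloxy)benzaldehyde 6 (not isolated)
Conditions: TIPSOTf (2.2 equiv), 2,6-lutidine (5 equiv), CH2Cl2, −78 → 0 °C; then TESOTf (1.3 equiv), 0 °C
Reagents that add atoms: triisopropylsilyl trifluoromethanesulfonate (TIPSOTf), CC(C)[Si](OS(=O)(=O)C(F)(F)F)(C(C)C)C(C)C; triethylsilyl trifluoromethanesulfonate (TESOTf), CC[Si](CC)(CC)OS(=O)(=O)C(F)(F)F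
Why: Silylation with silyl triflates and a hindered pyridine base: the bulky triflate takes both phenols, the chelated one included, far faster than the tertiary alcohol, which the smaller triflate then caps in the same flask. The product has silicon, not a C–H bond, on the oxygen ortho to the future carbene, and no O–H.

Step 5
Reactants: 7 2-[2-methyl-2-(triethylsilyloxy)propoxy]-4,6-bis(triisopropylsilyloxy)benzaldehyde
Product: 8 (E)-{2-[2-methyl-2-(triethylsilyloxy)propoxy]-4,6-bis(triisopropylsilyloxy)benzylidene}hydrazine
Conditions: N2H4 (1 M in THF, 6 equiv), AcOH (cat.), THF, 0 °C → rt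
Reagents that add atoms: hydrazine, NN
Why: Condensation of the aldehyde with hydrazine gives the hydrazone; excess anhydrous hydrazine in an aprotic solvent suppresses azine formation and spares the aryl silyl ethers.

Step 6
Reactants: 8 (E)-{2-[2-methyl-2-(triethylsilyloxy)propoxy]-4,6-bis(triisopropylsilyloxy)benzylidene}hydrazine
Product: 9 2-(diazomethyl)-1-[2-methyl-2-(triethylsilyloxy)propoxy]-3,5-bis(triisopropylsilyloxy)benzene
Conditions: activated MnO2 (8 equiv), MgSO4, CH2Cl2, 0 °C; cold filtration through Celite, solution used at once
Reagents that add atoms: none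
Why: Dehydrogenation of an unsubstituted hydrazone to the diazoalkane with MnO2, the classical access to aryldiazomethanes. The electron-rich diazo compound is acid-sensitive, so it is kept cold and dry and carried on as a solution.

Step 7
Reactants: 9 2-(diazomethyl)-1-[2-methyl-2-(triethylsilyloxy)propoxy]-3,5-bis(triisopropylsilyloxy)benzene
Product: 10 (S)-2-[2-(triethylsilyloxy)propan-2-yl]-4,6-bis(triisopropylsilyloxy)-2,3-dihydrobenzofuran
Conditions: Rh2(PTAD)4 (dirhodium tetrakis[(1-adamantyl)(N-phthalimido)acetate], 1 mol %; whichever enantiomer gives (S)-10), CH2Cl2, −20 °C → rt, 9 added over 2 h by syringe pump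
Reagents that add atoms: none
Why: The rhodium complex takes up the diazo carbon, the diazo group leaves as N2, and an electrophilic rhodium-bound carbene forms at the future C3; through a concerted, asynchronous three-centre transition state it inserts into one C–H bond of the OCH2 group and the catalyst is released. The closest known reaction type is the enantioselective 1,5 C–H insertion of hydrazone-derived donor carbenes into ether α-C–H bonds under chiral carboxylates of divalent rhodium, which gives 2,3-dihydrobenzofurans; the present carbene differs from those cases in bearing hydrogen in place of aryl or alkyl, and the CH2 lies next to a fully substituted carbon, so the route stands or falls here. The dihydrofuran closes by C2–C3 bond formation through the five-membered arrangement C3–C3a–C7a–O1–C2, the geometry that intramolecular insertions prefer. C2 is the only new stereocentre and is set by the chiral pocket of the four carboxylate ligands, which must distinguish the two enantiotopic hydrogens of an achiral substrate. Site selectivity is needed against longer-range insertion and O–H insertion: the ether oxygen activates only the 1,5 C–H bonds, the triisopropylsilyloxy group on the other ortho carbon puts silicon at the 1,5 distance, and the tertiary oxygen is capped. Chemoselectivity is needed against reaction of the carbene with a second diazo molecule (azine or stilbene formation): slow addition keeps the diazo concentration low and the carbene carbon is shielded by two ortho substituents. The three ring oxygens make the carbene a stabilised, selective donor type.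

Step 8
Reactants: 10 (S)-2-[2-(triethylsilyloxy)propan-2-yl]-4,6-bis(triisopropylsilyloxy)-2,3-dihydrobenzofuran
Product: 11 (S)-7-bromo-2-[2-(triethylsilyloxy)propan-2-yl]-4,6-bis(triisopropylsilyloxy)-2,3-dihydrobenzofuran
Conditions: NBS (1.0 equiv), CH2Cl2, −40 → 0 °C, dark
Reagents that add atoms: N-bromosuccinimide (NBS), O=C1CCC(=O)N1Br
Why: Electrophilic aromatic bromination: C7, ortho to the ring oxygen, corresponds to C8 of 5,7-dioxygenated chromans, the site such electrophiles attack, and C5 is screened by two flanking triisopropylsilyloxy groups. One equivalent at low temperature in the dark avoids a second bromination and benzylic attack.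

Step 9
Reactants: 12 3-(4-methoxyphenyl)propanoic acid
Product: 14 N-methoxy-N-methyl-3-(4-methoxyphenyl)propanamide, via 1-[3-(4-methoxyphenyl)propanoyl]imidazole 13 (not isolated)
Conditions: CDI (1.2 equiv), CH2Cl2, rt; then MeNHOMe·HCl (1.5 equiv), rt
Reagents that add atoms: N,O-dimethylhydroxylamine hydrochloride, CNOC.Cl
Why: Activation of the acid as its acyl imidazole and aminolysis (Weinreb amide synthesis).

Step 10
Reactants: 11 (S)-7-bromo-2-[2-(triethylsilyloxy)propan-2-yl]-4,6-bis(triisopropylsilyloxy)-2,3-dihydrobenzofuran; 14 N-methoxy-N-methyl-3-(4-methoxyphenyl)propanamide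
Product: 17 1-{(S)-2-[2-(triethylsilyloxy)propan-2-yl]-4,6-bis(triisopropylsilyloxy)-2,3-dihydrobenzofuran-7-yl}-3-(4-methoxyphenyl)propan-1-one, via 7-lithio dihydrobenzofuran 15 (not isolated), via lithium N-methoxy-N-methyl hemiaminal 16 (not isolated)
Conditions: n-BuLi (1.05 equiv), THF, −78 °C; then 14 (1.3 equiv), −78 → −20 °C; aq. NH4Cl
Reagents that add atoms: none
Why: Bromine–lithium exchange at −78 °C gives the C7 aryllithium without touching the silyl ethers, and its addition to the amide stops at the chelated tetrahedral adduct, which releases the ketone only on work-up (Weinreb ketone synthesis). The bulky triisopropylsilyl group is slow to migrate from O6 to C7 at this temperature.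

Step 11
Reactants: 17 1-{(S)-2-[2-(triethylsilyloxy)propan-2-yl]-4,6-bis(triisopropylsilyloxy)-2,3-dihydrobenzofuran-7-yl}-3-(4-methoxyphenyl)propan-1-one
Product: 18 1-[(S)-4,6-dihydroxy-2-(2-hydroxypropan-2-yl)-2,3-dihydrobenzofuran-7-yl]-3-(4-methoxyphenyl)propan-1-one
Conditions: TBAF (3.5 equiv), THF, 0 °C → rt; aq. NH4Cl
Reagents that add atoms: none
Why: Fluoride-induced Si–O cleavage removes both aryl triisopropylsilyl groups and the tertiary triethylsilyl group in one operation; nothing else in the molecule reacts with fluoride.

Step 12
Reactants: 18 1-[(S)-4,6-dihydroxy-2-(2-hydroxypropan-2-yl)-2,3-dihydrobenzofuran-7-yl]-3-(4-methoxyphenyl)propan-1-one; 19 3-chloro-3-methylbut-1-yne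
Product: 20 1-[(S)-6-hydroxy-2-(2-hydroxypropan-2-yl)-4-(2-methylbut-3-yn-2-yloxy)-2,3-dihydrobenzofuran-7-yl]-3-(4-methoxyphenyl)propan-1-one
Conditions: 19 (1.5 equiv), DBU (1.5 equiv), CuCl2 (1 mol %), MeCN, 0 °C → rt
Reagents that add atoms: none
Why: Copper-catalysed propargylic etherification of the more acidic, non-chelated C4 phenol by the tertiary propargylic chloride. The C6 hydroxyl is held in a hydrogen bond to the ketone, and the tertiary alcohol is not deprotonated by DBU.

Step 13
Reactants: 20 1-[(S)-6-hydroxy-2-(2-hydroxypropan-2-yl)-4-(2-methylbut-3-yn-2-yloxy)-2,3-dihydrobenzofuran-7-yl]-3-(4-methoxyphenyl)propan-1-one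
Product: 21 1-[(S)-6-hydroxy-2-(2-hydroxypropan-2-yl)-4-(2-methylbut-3-en-2-yloxy)-2,3-dihydrobenzofuran-7-yl]-3-(4-methoxyphenyl)propan-1-one
Conditions: H2 (1 atm), Pd/CaCO3 poisoned with Pb(OAc)2 (Lindlar catalyst), quinoline, EtOAc, rt
Reagents that add atoms: none
Why: Lindlar semihydrogenation of the terminal alkyne to the alkene; the poisoned catalyst leaves the ketone, the arenes and the product alkene untouched.

Step 14
Reactants: 21 1-[(S)-6-hydroxy-2-(2-hydroxypropan-2-yl)-4-(2-methylbut-3-en-2-yloxy)-2,3-dihydrobenzofuran-7-yl]-3-(4-methoxyphenyl)propan-1-one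
Product: 23 1-[(S)-4,6-dihydroxy-2-(2-hydroxypropan-2-yl)-5-(3-methylbut-2-en-1-yl)-2,3-dihydrobenzofuran-7-yl]-3-(4-methoxyphenyl)propan-1-one, via C5-prenyl cyclohexadienone 22 (not isolated)
Conditions: PhNEt2, 130 °C, degassed
Reagents that add atoms: none
Why: Aromatic Claisen rearrangement: the [3,3] shift moves the allyl unit from O4 to C5 with allylic transposition, so the tertiary ether delivers the linear 3-methylbut-2-enyl group, and tautomerisation of the dienone restores the phenol. C5 is the only ortho position of O4 that carries hydrogen, the amine solvent keeps the medium free of acid, and C2 is not involved.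

## Compound list

1 | 2,4,6-trihydroxybenzaldehyde | O=Cc1c(O)cc(O)cc1O | starting material
2 | 2-hydroxy-4,6-bis(methoxymethoxy)benzaldehyde | O=Cc1c(O)cc(OCOC)cc1OCOC | intermediate
3 | 2,2-dimethyloxirane | CC1(C)CO1 | starting material
4 | 2-(2-hydroxy-2-methylpropoxy)-4,6-bis(methoxymethoxy)benzaldehyde | O=Cc1c(OCC(C)(C)O)cc(OCOC)cc1OCOC | intermediate
5 | 2,4-dihydroxy-6-(2-hydroxy-2-methylpropoxy)benzaldehyde | O=Cc1c(OCC(C)(C)O)cc(O)cc1O | intermediate
6 | 2-(2-hydroxy-2-methylpropoxy)-4,6-bis(triisopropylsilyloxy)benzaldehyde | O=Cc1c(OCC(C)(C)O)cc(O[Si](C(C)C)(C(C)C)C(C)C)cc1O[Si](C(C)C)(C(C)C)C(C)C | intermediate (not isolated)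
7 | 2-[2-methyl-2-(triethylsilyloxy)propoxy]-4,6-bis(triisopropylsilyloxy)benzaldehyde | O=Cc1c(OCC(C)(C)O[Si](CC)(CC)CC)cc(O[Si](C(C)C)(C(C)C)C(C)C)cc1O[Si](C(C)C)(C(C)C)C(C)C | intermediate
8 | (E)-{2-[2-methyl-2-(triethylsilyloxy)propoxy]-4,6-bis(triisopropylsilyloxy)benzylidene}hydrazine | N/N=C/c1c(OCC(C)(C)O[Si](CC)(CC)CC)cc(O[Si](C(C)C)(C(C)C)C(C)C)cc1O[Si](C(C)C)(C(C)C)C(C)C | intermediate
9 | 2-(diazomethyl)-1-[2-methyl-2-(triethylsilyloxy)propoxy]-3,5-bis(triisopropylsilyloxy)benzene | [N-]=[N+]=Cc1c(OCC(C)(C)O[Si](CC)(CC)CC)cc(O[Si](C(C)C)(C(C)C)C(C)C)cc1O[Si](C(C)C)(C(C)C)C(C)C | intermediate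
10 | (S)-2-[2-(triethylsilyloxy)propan-2-yl]-4,6-bis(triisopropylsilyloxy)-2,3-dihydrobenzofuran | CC(C)[Si](Oc1cc(O[Si](C(C)C)(C(C)C)C(C)C)c2C[C@@H](C(C)(C)O[Si](CC)(CC)CC)Oc2c1)(C(C)C)C(C)C | intermediate
11 | (S)-7-bromo-2-[2-(triethylsilyloxy)propan-2-yl]-4,6-bis(triisopropylsilyloxy)-2,3-dihydrobenzofuran | CC(C)[Si](Oc1cc(O[Si](C(C)C)(C(C)C)C(C)C)c2C[C@@H](C(C)(C)O[Si](CC)(CC)CC)Oc2c1Br)(C(C)C)C(C)C | intermediate
12 | 3-(4-methoxyphenyl)propanoic acid | COc1ccc(CCC(=O)O)cc1 | starting material
13 | 1-[3-(4-methoxyphenyl)propanoyl]imidazole | COc1ccc(CCC(=O)n2ccnc2)cc1 | intermediate (not isolated)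
14 | N-methoxy-N-methyl-3-(4-methoxyphenyl)propanamide | COc1ccc(CCC(=O)N(C)OC)cc1 | intermediate
15 | [(S)-2-[2-(triethylsilyloxy)propan-2-yl]-4,6-bis(triisopropylsilyloxy)-2,3-dihydrobenzofuran-7-yl]lithium | CC(C)[Si](Oc1cc(O[Si](C(C)C)(C(C)C)C(C)C)c2C[C@@H](C(C)(C)O[Si](CC)(CC)CC)Oc2c1[Li])(C(C)C)C(C)C | intermediate (not isolated)
16 | lithium 1-{(S)-2-[2-(triethylsilyloxy)propan-2-yl]-4,6-bis(triisopropylsilyloxy)-2,3-dihydrobenzofuran-7-yl}-1-[methoxy(methyl)amino]-3-(4-methoxyphenyl)propan-1-olate (carbinol carbon unassigned) | COc1ccc(CCC(O[Li])(N(C)OC)c2c(O[Si](C(C)C)(C(C)C)C(C)C)cc(O[Si](C(C)C)(C(C)C)C(C)C)c3c2O[C@H](C(C)(C)O[Si](CC)(CC)CC)C3)cc1 | intermediate (not isolated)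
17 | 1-{(S)-2-[2-(triethylsilyloxy)propan-2-yl]-4,6-bis(triisopropylsilyloxy)-2,3-dihydrobenzofuran-7-yl}-3-(4-methoxyphenyl)propan-1-one | COc1ccc(CCC(=O)c2c(O[Si](C(C)C)(C(C)C)C(C)C)cc(O[Si](C(C)C)(C(C)C)C(C)C)c3c2O[C@H](C(C)(C)O[Si](CC)(CC)CC)C3)cc1 | intermediate
18 | 1-[(S)-4,6-dihydroxy-2-(2-hydroxypropan-2-yl)-2,3-dihydrobenzofuran-7-yl]-3-(4-methoxyphenyl)propan-1-one | COc1ccc(CCC(=O)c2c(O)cc(O)c3c2O[C@H](C(C)(C)O)C3)cc1 | intermediate
19 | 3-chloro-3-methylbut-1-yne | C#CC(C)(C)Cl | starting material
20 | 1-[(S)-6-hydroxy-2-(2-hydroxypropan-2-yl)-4-(2-methylbut-3-yn-2-yloxy)-2,3-dihydrobenzofuran-7-yl]-3-(4-methoxyphenyl)propan-1-one | COc1ccc(CCC(=O)c2c(O)cc(OC(C)(C)C#C)c3c2O[C@H](C(C)(C)O)C3)cc1 | intermediate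
21 | 1-[(S)-6-hydroxy-2-(2-hydroxypropan-2-yl)-4-(2-methylbut-3-en-2-yloxy)-2,3-dihydrobenzofuran-7-yl]-3-(4-methoxyphenyl)propan-1-one | COc1ccc(CCC(=O)c2c(O)cc(OC(C)(C)C=C)c3c2O[C@H](C(C)(C)O)C3)cc1 | intermediate
22 | (2S)-6-hydroxy-2-(2-hydroxypropan-2-yl)-7-[3-(4-methoxyphenyl)propanoyl]-5-(3-methylbut-2-en-1-yl)-2,3-dihydrobenzofuran-4(5H)-one (C5 unassigned) | COc1ccc(CCC(=O)C2=C(O)C(CC=C(C)C)C(=O)C3=C2O[C@H](C(C)(C)O)C3)cc1 | intermediate (not isolated)
23 | 1-[(S)-4,6-dihydroxy-2-(2-hydroxypropan-2-yl)-5-(3-methylbut-2-en-1-yl)-2,3-dihydrobenzofuran-7-yl]-3-(4-methoxyphenyl)propan-1-one | COc1ccc(CCC(=O)c2c(O)c(CC=C(C)C)c(O)c3c2O[C@H](C(C)(C)O)C3)cc1 | target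

## Step count and least certain steps

Total: 14 steps (13 in the main line and the one-step preparation of amide 14). Longest linear sequence: 13 steps, from 1 to 23 (steps 1 to 8 and 10 to 14).

**Step 7 (key step).**
- Risk: the carbene is consumed by a second molecule of the diazo compound before it inserts, because the C–H bond sits on a CH2 next to a fully substituted carbon and is inductively deactivated by the β-silyloxy group. The second risk is poor discrimination between the two enantiotopic hydrogens, since the carbene carries a small hydrogen where the precedented carbenes carry aryl or alkyl.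
- Fallback: the concerted insertion is replaced by a stepwise radical closure of the same bond. It sets out from aldehyde 7, which is condensed with 4-methylbenzenesulfonohydrazide to the N-tosylhydrazone N'-{2-[2-methyl-2-(triethylsilyloxy)propoxy]-4,6-bis(triisopropylsilyloxy)benzylidene}-4-methylbenzenesulfonohydrazide F1. With Cs2CO3 and a D2-symmetric chiral amidoporphyrin complex of divalent cobalt, Co(3,5-Di-t-Bu-ChenPhyrin), in toluene at 40 °C, the diazo compound 9 is released slowly and becomes a cobalt-bound benzylic radical. This abstracts a hydrogen atom from the OCH2 group through a six-membered transition state, and the resulting α-oxy radical closes the ring by substitution at the Co–C bond. Hydrogen-atom abstraction is less sensitive to the inductive deactivation, and such cobalt carbene radicals dimerise little. The sequence comes back to the route at 10.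

**Step 5.**
- Risk: loss of silyl groups, since the silyloxy groups ortho and para to the formyl group are vinylogous silyl esters and hydrazine attacks silicon readily; also condensation of the hydrazone with a second aldehyde molecule.
- Fallback: free hydrazine and a separately prepared diazo solution are avoided. From aldehyde 7, condensation with 2-(trifluoromethyl)benzenesulfonohydrazide gives N'-{2-[2-methyl-2-(triethylsilyloxy)propoxy]-4,6-bis(triisopropylsilyloxy)benzylidene}-2-(trifluoromethyl)benzenesulfonohydrazide F2. Deprotonation with NaH and warming to about 30 °C in CH2Cl2 in the presence of Rh2(PTAD)4 of the required handedness releases 9 by loss of the sulfinate (Bamford–Stevens reaction), and it is consumed as it forms. The sequence comes back to the route at 10.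

**Step 8.**
- Risk: attack at the wrong site or a second bromination. Both C5 and C7 are activated by three oxygens, and if the silyl groups turn away from C5 the electronic preference for the position para to O1 could show.
- Fallback: electrophilic substitution is replaced by coordination-directed deprotonation. From 10, s-BuLi/TMEDA in THF at −78 °C should remove the C7 hydrogen, because O1 is the only oxygen able to bind lithium (the silyloxy groups are poor ligands and screen C5). This gives aryllithium 15 directly and comes back to the route at 15 in step 10. The fallback makes no new compound (F0).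

**Step 10.**
- Risk: slow acyl transfer to the hindered aryllithium, which leaves time for migration of the triisopropylsilyl group from O6 to C7 or for deprotonation of the amide at its α-CH2.
- Fallback: addition and oxidation in two stages. Aryllithium 15, made from 11 as before, is trapped at −78 °C with the far more electrophilic commercial 3-(4-methoxyphenyl)propanal to give 1-{(S)-2-[2-(triethylsilyloxy)propan-2-yl]-4,6-bis(triisopropylsilyloxy)-2,3-dihydrobenzofuran-7-yl}-3-(4-methoxyphenyl)propan-1-ol F3 as both carbinol epimers. Dess–Martin periodinane oxidises it to the ketone, and the sequence comes back to the route at 17.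

**Step 14.**
- Risk: ionisation of the tertiary allylic C–O bond (the leaving group is a para-acyl phenoxide) with loss of the five-carbon unit in place of the sigmatropic shift, or acid-induced cyclisation of the product phenol onto the prenyl group.
- Fallback: direct C-alkylation. From phenol 18, prenyl bromide in 10% aqueous KOH at 0 °C alkylates the hydrogen-bonded phenoxide through carbon at C5, the only unsubstituted ring position; O-alkylated material is separated. This replaces steps 12 to 14 and comes back to the route at 23. The fallback makes no new compound (F0).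

## Further compounds

F1 | step 7 | N'-{2-[2-methyl-2-(triethylsilyloxy)propoxy]-4,6-bis(triisopropylsilyloxy)benzylidene}-4-methylbenzenesulfonohydrazide | Cc1ccc(cc1)S(=O)(=O)N/N=C/c1c(OCC(C)(C)O[Si](CC)(CC)CC)cc(O[Si](C(C)C)(C(C)C)C(C)C)cc1O[Si](C(C)C)(C(C)C)C(C)C
F2 | step 5 | N'-{2-[2-methyl-2-(triethylsilyloxy)propoxy]-4,6-bis(triisopropylsilyloxy)benzylidene}-2-(trifluoromethyl)benzenesulfonohydrazide | FC(F)(F)c1ccccc1S(=O)(=O)N/N=C/c1c(OCC(C)(C)O[Si](CC)(CC)CC)cc(O[Si](C(C)C)(C(C)C)C(C)C)cc1O[Si](C(C)C)(C(C)C)C(C)C
F0 | step 8 | none | none
F3 | step 10 | 1-{(S)-2-[2-(triethylsilyloxy)propan-2-yl]-4,6-bis(triisopropylsilyloxy)-2,3-dihydrobenzofuran-7-yl}-3-(4-methoxyphenyl)propan-1-ol (carbinol epimers) | COc1ccc(CCC(O)c2c(O[Si](C(C)C)(C(C)C)C(C)C)cc(O[Si](C(C)C)(C(C)C)C(C)C)c3c2O[C@H](C(C)(C)O[Si](CC)(CC)CC)C3)cc1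
F0 | step 14 | none | none
A1 | alternative 1 | methyl 9-(4-methoxyphenyl)-2-(3-methylbut-2-en-1-yl)-3,5,7-trioxononanoate | COC(=O)C(CC=C(C)C)C(=O)CC(=O)CC(=O)CCc1ccc(OC)cc1
A2 | alternative 1 | 1-[2,4,6-trihydroxy-3-(3-methylbut-2-en-1-yl)phenyl]-3-(4-methoxyphenyl)propan-1-one | COc1ccc(CCC(=O)c2c(O)cc(O)c(CC=C(C)C)c2O)cc1
A3 | alternative 2 | [2-hydroxy-4,6-bis(methoxymethoxy)benzyl]trimethylammonium iodide | C[N+](C)(C)Cc1c(O)cc(OCOC)cc1OCOC.[I-]
A4 | alternative 2 | 3,5-bis(methoxymethoxy)-6-methylidenecyclohexa-2,4-dien-1-one | C=C1C(=O)C=C(OCOC)C=C1OCOC
A5 | alternative 2 | methyl (S)-4,6-bis(methoxymethoxy)-2,3-dihydrobenzofuran-2-carboxylate | COCOc1cc(OCOC)c2C[C@@H](C(=O)OC)Oc2c1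
A6 | alternative 3 | (S)-4-(methoxymethoxy)-2-[2-(methoxymethoxy)propan-2-yl]-5-(3-methylbut-2-en-1-yl)-7-(trimethylsilyl)-2,3-dihydrobenzofuran-6-yl trifluoromethanesulfonate | COCOc1c(CC=C(C)C)c(OS(=O)(=O)C(F)(F)F)c([Si](C)(C)C)c2O[C@H](C(C)(C)OCOC)Cc12
A7 | alternative 3 | (S)-4-(methoxymethoxy)-2-[2-(methoxymethoxy)propan-2-yl]-5-(3-methylbut-2-en-1-yl)-6,7-didehydro-2,3-dihydrobenzofuran | COCOC1=C(CC=C(C)C)C#CC2=C1C[C@@H](C(C)(C)OCOC)O2
A8 | alternative 3 | (S)-1-[6-hydroxy-4-(methoxymethoxy)-2-[2-(methoxymethoxy)propan-2-yl]-5-(3-methylbut-2-en-1-yl)-2,3-dihydrobenzofuran-7-yl]-3-(4-methoxyphenyl)propan-1-one | COCOc1c(CC=C(C)C)c(O)c(C(=O)CCc3ccc(OC)cc3)c2O[C@H](C(C)(C)OCOC)Cc12
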